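- Decide first to follow the coupling partner, concentration B, and hang the substrate curve on it.

in all of them: substrate 0.80 M

| run | coupling partner | capture agent | remark | time |
|---|---|---|---|---|
| larch | 1.44 M | 0.040 M | the very flask that is asked about, followed so far |  |
| ash | 2.9 M | 0.040 M | run made earlier |  |
| flask | 1.44 M | 0.0400 M |  | 6.0 min |

larch run (percent of the substrate charged)

| time / s | substrate / % | tris adduct / % | side product / % |
|---|---|---|---|
| 10.0 | 80.8 | 0.6 | 1.9 |
| 12.0 | 76.8 | 0 | 1.2 |
| 30.0 | 57.1 | 4.7 | 7.7 |
| 80.0 | 31.0 | 17.9 | 21.7 |

ash run (percent of the substrate charged)

| time / min | substrate / % | tris adduct / % | side product / % |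
|---|---|---|---|
| 0.200 | 60.2 | 4.3 | 3.0 |
| 0.417 | 37.6 | 15.2 | 7.5 |
| 1.00 | 13.8 | 42.4 | 18.3 |
| 2.50 | 2.2 | 65.1 | 27.0 |

(each reading ± 0.5 percentage points)

- the earlier runs were read with a standard deviation of 0.5 percentage points
- the reaction counts as stopped when no species that holds the substrate changes by six tenths of a point or more over the second half of the time

1. the state of affairs at 6.0 min: stopped, and by what, or still going (the coupling partner has run out first / it is still moving / all of the substrate has reacted)
2. share of the substrate used up at 6.0 min
3. tris adduct at 6.0 min, in percent of the substrate charged
4. side product at 6.0 min, in percent of the substrate charged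
5. bis adduct at 6.0 min, in percent of the substrate charged
6. amount of tris adduct if the flask were left three thousand times as long, in percent of the substrate charged

- Test the order. Treat substrate loss as first order in substrate and in B, with constant k, so that it is pseudo-first-order while B stands near its charge. The earliest readings give k = 0.875 /M/min in ash and 0.917 /M/min in larch, though ash holds twice the partner.
- Define the partner budget b, the partner charged per substrate charged: in larch, b = 1.80.
- Count the bill in the same units: one partner per substrate reacted, one more per bis adduct, two more per tris adduct, none more per side product.
- Check this count on larch. It leaves B at about 1.02 M at 30.0 s and 0.602 M at 80.0 s, both slightly high since bis adduct goes unread. Between them the substrate readings give k = 0.903 /M/min, so the count holds.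
- Draw the larch curve. It starts at a fractional slope of 1.30 /min, and the knee shows by 80.0 s, where the slope is 0.544 /min.
- Continue past the knee. As a rough assumption, hold B at its reckoned ratio to substrate at that knee, 2.43. This hyperbolic tail leaves about 8.77 % substrate at 6.0 min, still moving. The unread 29.4 % can still draw partner without using substrate, so the ratio should fall and this estimate probably sits low.
- Take the level it runs into: with substrate gone and partner as limiting reagent, tris adduct reaches (b − 1)/2 = 40.0 %.
- The forecast, charging the side product “about two partner equivalents overall” where my count charges one, says it is still moving, with conversion 88.5 %, tris adduct 31.5 %, side product 52.5 %, bis adduct 4.5 % and a long-run tris adduct of 33 %.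
- The flask gives it is still moving, with conversion 89.7 %, tris adduct 35.3 %, side product 48.1 %, bis adduct 2.49 % and a long-run tris adduct of 38.9 %.

    substrate + coupling partner → first product + released group (k = 0.0160 /M/s)
    coupling partner + first product → bis adduct + released group (k = 0.0180 /M/s)
    coupling partner + bis adduct → tris adduct + released group (k = 0.0440 /M/s)
    first product → side product (k = 0.0130 /s)
    first product + capture agent → trapped intermediate (k = 0.0130 /M/s)

- Hold the budget against both flasks. In this flask the bill, conversion plus twice tris adduct plus bis adduct, is 1.63, and with 9.5 % of its partner left, the partner used from b is 1.63 per substrate charged. The long-run tris adduct of 38.9 % stands beside the level of 40.0 %. The neighbour flask, charged with 0.86 M of partner, has b = 1.07. Its bill is 1.03 against 1.03 used. At 6.0 min that flask holds 14.4 % tris adduct, with 30.2 % substrate and 4.2 % of its partner left.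

The runs were computed on assumed constants; noise was put on by code.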